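All runs stem from a simulated flask with constants of no real substance; scatter was added.

Theta carries 2.21 times the charge of zeta, yet by 40.0 h it has made 1.36 times the product, so product does not follow the charge.

all flasks: gas phase 57 mM (held)
- zeta: starting material 0.34 M; run made earlier
- theta: starting material 0.75 M; run made earlier
- flask: starting material 0.50 M; time 50 h

| run | time / h | product / % | starting material / % |
|---|---|---|---|
| zeta | 3.00 | 3 | 69 |
| zeta | 5.00 | 4 | 72 |
| zeta | 8.00 | 7 | 71 |
| zeta | 12.0 | 15 | 67 |
| zeta | 15.0 | 16 | 61 |
| zeta | 25.0 | 25 | 55 |
| zeta | 40.0 | 47 | 41 |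
| theta | 2.00 | 2 | 73 |
| theta | 6.00 | 3 | 71 |
| theta | 12.0 | 9 | 68 |
| theta | 15.0 | 7 | 65 |
| theta | 25.0 | 15 | 61 |
| theta | 30.0 | 24 | 59 |
| theta | 40.0 | 29 | 51 |

(readings scatter by 2 percentage points)

- the earlier runs were read with a standard deviation of 2 percentage points
- at the start none of the gas phase is in solution

- ash: doubling the saturation concentration of gas phase, all else as stated
- oak: doubling the transfer coefficient of the gas phase, all else as stated

- amount of product at 50 h, in percent of the starting material charged
- concentration of dissolved gas in solution at 12 h, in percent of saturation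
- the change that raises the amount of product at 50 h, in percent of the starting material charged most ("none" if none brings more than 2 percentage points) (ash / oak / none)
- amount of product at 50 h, in percent of the starting material charged, after ash

A note for whoever takes over this flask. In zeta the starting material reads 69 % at 3.00 h with product at 3 %, so I count a quick side store as unreacted charge, the fraction u. Zeta makes 0.00400 M h⁻¹ at mean u of 0.765, theta 0.00544 M h⁻¹ at 0.855. I read the rate as a gas ceiling of 0.00722 M h⁻¹, the product per hour that gas uptake allows with starting material in excess, times u/(u+κ), with κ a demand level as a fraction of the charge. Gas uptake is then a partly rate-limiting step.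

For this flask the ceiling over 50 h is 72.2 % of the charge and κ is 0.419. The full charge gives 50.8 %; putting the mean u back gives 46.2 %, then 46.7 %, my figure. Dissolved gas at 12 h should be κ/(κ+u), 32.1 % of saturation.

Don't touch the transfer first. Ash doubles the ceiling and keeps κ, and its rounds go 80.8 %, 84.7 %, 83.5 %. Oak doubles both and reaches about 63.3 %, less than ash.

The forecast says 44 % (39 % to 49 %), 32 % of saturation, ash and 76 % after it, lower than mine on product, and reads “partial limitation by gas transfer”.

The flask gives 46.3 %, 31.4 %, ash and 77.0 %.

    gas phase ⇌ dissolved gas, rate k1*(csat - [dissolved gas]) (kL = 4.10 × 10⁻⁵ s⁻¹)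
    starting material + dissolved gas → product (k = 2.40 × 10⁻⁴ L mol⁻¹ s⁻¹)
    2 starting material → homo dimer (k = 7.60 × 10⁻⁹ L mol⁻¹ s⁻¹)
    dissolved gas → decomposed reagent (k = 6.80 × 10⁻⁶ s⁻¹)
    starting material ⇌ dormant form (K = 0.330, k = 1.50 × 10⁻⁴ s⁻¹)

In this flask dissolved gas has a half-life of 1.6 h against the starting material as charged, shorter than the 4.70 h half-time of its uptake. It stands at 31.4 % of saturation at 12 h. For the neighbour with 2.0 M, the same ceiling is 18.0 % of its charge, and the rounds give 16.2 %. That flask holds 18.1 % product at 50 h.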